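**Plan** (target numbered as bicyclo[3.3.1]non-2-ene: C-1 and C-2 carry CHO, C-5 the methyl, C-8 the side chain, C-9 the acetate)
Retrosynthesis: acetate and both aldehydes ← triol ← butenolide-fused bicyclo[3.3.1]nonan-9-one; then C-5–C-9 and C-6–C-7 are cut together, which opens both carbocycles to a spiro cyclobutanone–γ-lactone with a 3-methylbut-3-enyl chain; that is cut at C-1–CH2O and C-2–C-3 (enone three-component coupling), and the cyclobutanone is traced to (R)-citronellal.
Enabling feature: ring C-1/C-9/C-5/C-6/C-7/C-8 is a cyclohexanone at C-9 between two quaternary carbons, i.e. a cyclobutanone (C-9, C-1, C-8, C-7) into whose C-9–C-7 bond the C-5=C-6 olefin, tethered through C-2–C-4, has been inserted.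
Forward: citronellal → 3-substituted cyclobutanone → aldol/dehydration → conjugate addition–hydroxymethylation–lactonisation → rhodium-catalysed olefin insertion closes both six-membered carbocycles at once → desaturation, reduction, acetylation, oxidation.
Stereochemistry: side-chain centre from (R)-citronellal; C-8 by catalyst-controlled choice between diastereotopic methylenes; C-1 by hydroxymethylation anti to the C-8 substituent; C-5 forced by the bridge; C-9 by hydride attack from the face of the unsaturated ring.

Key step: step 7

Assumption: the D-proline-derived catalyst of step 4 is assigned as the one that functionalises the required methylene by analogy with enamine-aldol transition-state models; if the sense is opposite, its enantiomer is used.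

Step 1
Reactants: 1 (R)-citronellal
Product: 3 2-[(2R)-6-methylhept-5-en-2-yl]propane-1,3-diol, via hydroxymethyl aldehyde 2 (not isolated)
Conditions: aq. CH2O, (S)-α,α-diphenylprolinol trimethylsilyl ether (10 mol %), pH 7 buffer, PhMe, rt; then NaBH4, MeOH, 0 °C
Reagents that add atoms: formaldehyde, C=O
Why: Amine-catalysed α-hydroxymethylation (enamine aldol with formaldehyde) and borohydride reduction should give the 1,3-diol, whose former α-carbon carries two identical arms and is no stereocentre, so no selectivity is needed and the citronellal centre is untouched.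

Step 2
Reactants: 3 2-[(2R)-6-methylhept-5-en-2-yl]propane-1,3-diol
Product: 4 (6R)-8-bromo-7-(bromomethyl)-2,6-dimethyloct-2-ene
Conditions: CBr4, PPh3, CH2Cl2, 0 °C → rt
Reagents that add atoms: carbon tetrabromide, BrC(Br)(Br)Br
Why: Appel reaction, in which both primary alkoxyphosphonium ions are displaced by bromide (SN2) while the trisubstituted olefin is inert.

Step 3
Reactants: 4 (6R)-8-bromo-7-(bromomethyl)-2,6-dimethyloct-2-ene
Product: 6 3-[(2R)-6-methylhept-5-en-2-yl]cyclobutan-1-one, via isocyano sulfone 5 (not isolated)
Conditions: TosMIC, NaH, DMSO–Et2O, rt; then aq. HCl, Et2O, rt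
Reagents that add atoms: p-toluenesulfonylmethyl isocyanide (TosMIC), Cc1ccc(cc1)S(=O)(=O)C[N+]#[C-]; water, O
Why: Van Leusen ketone synthesis, in which the TosMIC carbon is alkylated twice (the second time as a 4-exo-tet closure) and acid hydrolysis unmasks the ketone; C-3 of the symmetric cyclobutanone is not a stereocentre.

Step 4
Reactants: 6 3-[(2R)-6-methylhept-5-en-2-yl]cyclobutan-1-one; 7 ethyl glyoxylate
Product: 8 ethyl 2-hydroxy-2-[(1R,2S)-2-[(2R)-6-methylhept-5-en-2-yl]-4-oxocyclobutyl]acetate (carbinol epimers)
Conditions: N-(p-tolylsulfonyl)-D-prolinamide (20 mol %), CH2Cl2, 0 °C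
Reagents that add atoms: none
Why: Enamine-catalysed direct aldol addition to the electrophilic glyoxylate, in which the chiral enamine reacts on one face and readily only at the methylene where that face is anti to the C-3 substituent, so the catalyst enantiomer selects one diastereotopic methylene and thereby fixes the ring CH centre (2S); the other two new centres are removed in step 5.

Step 5
Reactants: 8 ethyl 2-hydroxy-2-[(1R,2S)-2-[(2R)-6-methylhept-5-en-2-yl]-4-oxocyclobutyl]acetate
Product: 10 ethyl (2E)-2-[(2S)-2-[(2R)-6-methylhept-5-en-2-yl]-4-oxocyclobutylidene]acetate (either olefin geometry serves), via methanesulfonate 9 (not isolated)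
Conditions: MsCl, Et3N, CH2Cl2, 0 °C → rt
Reagents that add atoms: none
Why: Mesylation and E1cB elimination through the ketone enolate complete the aldol condensation; the ring CH centre should not epimerise because its deprotonation would need an endocyclic cyclobutene double bond.

Step 6
Reactants: 10 ethyl (2E)-2-[(2S)-2-[(2R)-6-methylhept-5-en-2-yl]-4-oxocyclobutylidene]acetate; 11 4-bromo-2-methylbut-1-ene
Product: 15 (3S,4S)-3-[(2R)-6-methylhept-5-en-2-yl]-8-(3-methylbut-3-en-1-yl)-6-oxaspiro[3.4]octane-1,7-dione (C-8 epimers), via Grignard reagent 12 (not isolated), via bromomagnesium enolate 13 (not isolated), via hydroxymethyl keto ester 14 (not isolated)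
Conditions: 11, Mg, THF; 10, CuBr·SMe2 (20 mol %), THF, −78 °C; CH2O (gas), −78 → −20 °C; aq. NH4Cl; then p-TsOH (cat.), CH2Cl2, rt
Reagents that add atoms: formaldehyde, C=O
Why: Copper-catalysed conjugate addition of the Grignard reagent to the carbon β to the ketone gives the ring enolate regiospecifically, which adds to formaldehyde (aldol) on the face anti to the neighbouring side chain, so the new quaternary carbon carries CH2OH trans and the ester-bearing carbon cis to that side chain, and the γ-hydroxy ester then lactonises.

Step 7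
Reactants: 15 (3S,4S)-3-[(2R)-6-methylhept-5-en-2-yl]-8-(3-methylbut-3-en-1-yl)-6-oxaspiro[3.4]octane-1,7-dione
Product: 16 (1S,5R,8S)-1-(hydroxymethyl)-5-methyl-8-[(2R)-6-methylhept-5-en-2-yl]-9-oxobicyclo[3.3.1]nonane-2-carboxylic acid γ-lactone (C-2 epimers)
Conditions: [Rh(C2H4)2Cl]2 (5 mol %), P[3,5-(CF3)2C6H3]3 (24 mol %), 2-amino-3-picoline (50 mol %), 1,4-dioxane, 130 °C; then aq. NH4Cl
Reagents that add atoms: none
Why: Proposed new method: the cyclobutanone condenses reversibly with 2-amino-3-picoline to a ketimine whose pyridine nitrogen directs monovalent rhodium into the C-1–C-2 bond of 15 (carbonyl carbon–ring methylene), the five-membered trivalent rhodacycle inserts the tethered 1,1-disubstituted olefin with the iminoacyl carbon bonding to the substituted olefin carbon, and C(sp3)–C(sp3) reductive elimination joins the ring methylene to the olefin CH2 before the imine is hydrolysed. The closest known reaction type is the rhodium-catalysed intramolecular carboacylation of olefins by cyclobutanone C–C activation with the olefin tethered at C-3, which puts the carbonyl in a three-atom bridge; a tether on the quaternary α-carbon with cleavage of the distal C–C bond, needed here to put the carbonyl on the one-carbon bridge, has not been shown. The carbocycle C-1 to C-5 with C-9 closes in the migratory insertion as a 6-exo event, and the cyclohexanone C-5 to C-9 with C-1 closes in the reductive elimination from a seven-membered rhodacycle, driven by release of four-ring strain. The only new stereocentre, the methyl-bearing bridgehead C-5, can form only cis-bridged to the existing quaternary C-1 and is set by it, while C-1, C-8 and the side-chain centre are untouched; the lactone α-carbon is epimerisable, so both epimers can react through the one whose chain faces the ketone. The step needs oxidative addition on the methylene side and not into the bond to the quaternary carbon (which would give a fused hydrindanone), and insertion with the acyl carbon on the internal olefin carbon; the first should be secured by the imine geometry (pyridyl anti to the quaternary carbon) and sterics, the second by the three-atom tether, which allows only the six-membered closure and leaves a rhodium alkyl without β-hydrogen.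

Step 8
Reactants: 16 keto lactone
Product: 19 (1S,5R,8S)-1-(hydroxymethyl)-5-methyl-8-[(2R)-6-methylhept-5-en-2-yl]-9-oxobicyclo[3.3.1]non-2-ene-2-carboxylic acid γ-lactone, via lithium enolate 17 (not isolated), via phenylselanyl lactone 18 (not isolated)
Conditions: LiN(SiMe3)2, THF, −78 °C; PhSeBr; then NaIO4, NaHCO3, THF–MeOH–H2O, rt
Reagents that add atoms: none
Why: Selenenylation of the lactone enolate (the only enolisable position, since both ketone α-carbons are quaternary) and syn-elimination of the selenoxide, which can only take a hydrogen from C-3 because C-1 is quaternary, should install the C-2=C-3 double bond.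

Step 9
Reactants: 19 keto butenolide
Product: 20 (1S,5R,8S,9R)-1,2-bis(hydroxymethyl)-5-methyl-8-[(2R)-6-methylhept-5-en-2-yl]bicyclo[3.3.1]non-2-en-9-ol
Conditions: i-Bu2AlH (6 equiv), CH2Cl2, −78 → 0 °C; aq. potassium sodium tartrate
Reagents that add atoms: none
Why: Hydride reduction, in which the butenolide is reduced 1,2 to the allylic diol and the bridging ketone is attacked from the face over the unsaturated ring (flattened, one axial hydrogen) and not over the saturated ring (axial hydrogens at C-6 and C-8), which should place the hydroxyl syn to the C-6–C-8 bridge (9R).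

Step 10
Reactants: 20 triol
Product: 21 (1S,5R,8S,9R)-5-methyl-8-[(2R)-6-methylhept-5-en-2-yl]-1,2-bis[(triethylsilyloxy)methyl]bicyclo[3.3.1]non-2-en-9-ol
Conditions: Et3SiCl (2.2 equiv), imidazole, CH2Cl2, 0 °C
Reagents that add atoms: chlorotriethylsilane, CC[Si](Cl)(CC)CC
Why: Silylation, in which the two primary alcohols react and the secondary alcohol between two quaternary bridgeheads is left free.

Step 11
Reactants: 21 bis(triethylsilyl) ether
Product: 22 (1S,5R,8S,9R)-5-methyl-8-[(2R)-6-methylhept-5-en-2-yl]-1,2-bis[(triethylsilyloxy)methyl]bicyclo[3.3.1]non-2-en-9-yl acetate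
Conditions: Ac2O, DMAP, Et3N, CH2Cl2, rt
Reagents that add atoms: acetic anhydride, CC(=O)OC(C)=O
Why: DMAP-catalysed acylation of the remaining secondary alcohol with retention at C-9.

Step 12
Reactants: 22 acetate bis(triethylsilyl) ether
Product: 24 (1R,5R,8S,9R)-1,2-diformyl-5-methyl-8-[(2R)-6-methylhept-5-en-2-yl]bicyclo[3.3.1]non-2-en-9-yl acetate, via bis(alkoxysulfonium) salt 23 (not isolated)
Conditions: (COCl)2, DMSO, CH2Cl2, −78 → −30 °C; then Et3N, −78 °C → rt
Reagents that add atoms: none
Why: Swern oxidation applied directly to primary triethylsilyl ethers (the chlorosulfonium ion takes the silyl ether oxygen, Et3SiCl leaves and the alkoxysulfonium ylide collapses to the aldehyde) should give the enal and the neopentyl aldehyde without a free hydroxy-acetate stage, and as C-1 is quaternary neither epimerisation nor β-elimination of acetate is possible.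

**Compound list**
1 | (R)-citronellal, (3R)-3,7-dimethyloct-6-enal | O=CC[C@H](C)CCC=C(C)C | starting material
2 | (3R)-2-(hydroxymethyl)-3,7-dimethyloct-6-enal (C-2 epimers) | O=CC(CO)[C@H](C)CCC=C(C)C | intermediate
3 | 2-[(2R)-6-methylhept-5-en-2-yl]propane-1,3-diol | OCC(CO)[C@H](C)CCC=C(C)C | intermediate
4 | (6R)-8-bromo-7-(bromomethyl)-2,6-dimethyloct-2-ene | BrCC(CBr)[C@H](C)CCC=C(C)C | intermediate
5 | 1-isocyano-3-[(2R)-6-methylhept-5-en-2-yl]-1-(p-tolylsulfonyl)cyclobutane | [C-]#[N+]C1(S(=O)(=O)c2ccc(C)cc2)CC(C1)[C@H](C)CCC=C(C)C | intermediate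
6 | 3-[(2R)-6-methylhept-5-en-2-yl]cyclobutan-1-one | O=C1CC(C1)[C@H](C)CCC=C(C)C | intermediate
7 | ethyl glyoxylate | CCOC(=O)C=O | starting material
8 | ethyl 2-hydroxy-2-[(1R,2S)-2-[(2R)-6-methylhept-5-en-2-yl]-4-oxocyclobutyl]acetate (carbinol epimers) | O=C1C[C@@H]([C@H](C)CCC=C(C)C)[C@@H]1C(O)C(=O)OCC | intermediate
9 | methanesulfonate of 8 | O=C1C[C@@H]([C@H](C)CCC=C(C)C)[C@@H]1C(OS(C)(=O)=O)C(=O)OCC | intermediate
10 | ethyl (2E)-2-[(2S)-2-[(2R)-6-methylhept-5-en-2-yl]-4-oxocyclobutylidene]acetate | O=C1C[C@@H]([C@H](C)CCC=C(C)C)/C1=C\C(=O)OCC | intermediate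
11 | 4-bromo-2-methylbut-1-ene | C=C(C)CCBr | starting material
12 | (3-methylbut-3-en-1-yl)magnesium bromide | C=C(C)CC[Mg]Br | intermediate
13 | bromomagnesium enolate from conjugate addition of 12 to 10 | CCOC(=O)C(CCC(C)=C)C1=C(O[Mg]Br)C[C@H]1[C@H](C)CCC=C(C)C | intermediate
14 | ethyl 2-[(1S,2S)-1-(hydroxymethyl)-2-[(2R)-6-methylhept-5-en-2-yl]-4-oxocyclobutyl]-5-methylhex-5-enoate (C-2 epimers) | O=C1C[C@@H]([C@H](C)CCC=C(C)C)[C@@]1(CO)C(CCC(C)=C)C(=O)OCC | intermediate
15 | (3S,4S)-3-[(2R)-6-methylhept-5-en-2-yl]-8-(3-methylbut-3-en-1-yl)-6-oxaspiro[3.4]octane-1,7-dione (C-8 epimers) | O=C1C[C@@H]([C@H](C)CCC=C(C)C)[C@]12COC(=O)C2CCC(C)=C | intermediate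
16 | (1S,5R,8S)-1-(hydroxymethyl)-5-methyl-8-[(2R)-6-methylhept-5-en-2-yl]-9-oxobicyclo[3.3.1]nonane-2-carboxylic acid γ-lactone (C-2 epimers) | O=C1[C@@]2(C)CCC3C(=O)OC[C@@]13[C@H]([C@H](C)CCC=C(C)C)CC2 | intermediate
17 | lithium enolate of lactone 16 | O=C1[C@@]2(C)CCC3=C(O[Li])OC[C@@]13[C@H]([C@H](C)CCC=C(C)C)CC2 | intermediate
18 | 2-(phenylselanyl) derivative of lactone 16 | O=C1[C@@]2(C)CCC3([Se]c4ccccc4)C(=O)OC[C@@]13[C@H]([C@H](C)CCC=C(C)C)CC2 | intermediate
19 | (1S,5R,8S)-1-(hydroxymethyl)-5-methyl-8-[(2R)-6-methylhept-5-en-2-yl]-9-oxobicyclo[3.3.1]non-2-ene-2-carboxylic acid γ-lactone | O=C1[C@@]2(C)CC=C3C(=O)OC[C@@]13[C@H]([C@H](C)CCC=C(C)C)CC2 | intermediate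
20 | (1S,5R,8S,9R)-1,2-bis(hydroxymethyl)-5-methyl-8-[(2R)-6-methylhept-5-en-2-yl]bicyclo[3.3.1]non-2-en-9-ol | O[C@@H]1[C@@]2(C)CC=C(CO)[C@]1(CO)[C@H]([C@H](C)CCC=C(C)C)CC2 | intermediate
21 | (1S,5R,8S,9R)-5-methyl-8-[(2R)-6-methylhept-5-en-2-yl]-1,2-bis[(triethylsilyloxy)methyl]bicyclo[3.3.1]non-2-en-9-ol | O[C@@H]1[C@@]2(C)CC=C(CO[Si](CC)(CC)CC)[C@]1(CO[Si](CC)(CC)CC)[C@H]([C@H](C)CCC=C(C)C)CC2 | intermediate
22 | 9-acetate of 21 | CC(=O)O[C@@H]1[C@@]2(C)CC=C(CO[Si](CC)(CC)CC)[C@]1(CO[Si](CC)(CC)CC)[C@H]([C@H](C)CCC=C(C)C)CC2 | intermediate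
23 | bis(alkoxydimethylsulfonium) dichloride from 22 | CC(=O)O[C@@H]1[C@@]2(C)CC=C(CO[S+](C)C)[C@]1(CO[S+](C)C)[C@H]([C@H](C)CCC=C(C)C)CC2.[Cl-].[Cl-] | intermediate
24 | (1R,5R,8S,9R)-1,2-diformyl-5-methyl-8-[(2R)-6-methylhept-5-en-2-yl]bicyclo[3.3.1]non-2-en-9-yl acetate | CC(=O)O[C@@H]1[C@@]2(C)CC=C(C=O)[C@]1(C=O)[C@H]([C@H](C)CCC=C(C)C)CC2 | target

Total step count: 12. Longest linear sequence: 12 steps (1 → 24).

**Steps most likely to fail**

1. Step 7. What may go wrong: oxidative addition into the bond to the quaternary carbon (leading to a fused ring system), decarbonylation of the rhodacycle, or failure of the hindered olefin to insert. Fallback, from 15 back to 16, by known reactions that make the two bonds one after the other. Palladium-catalysed α-vinylation of the ketone at its only enolisable carbon (vinyl bromide, Pd2(dba)3, P(t-Bu)3, LiN(SiMe3)2), then kinetic protonation of the re-formed enolate from the face anti to the side chain, should give the cis-2-vinylcyclobutanone F1 with the vinyl group on the side of the tether. Ring-closing metathesis of the vinyl group with the 1,1-disubstituted olefin (second-generation Hoveyda–Grubbs catalyst, high dilution) would close an eight-membered ring and give the bridged 2-alkenylcyclobutanone F2. A thermal or photochemical 1,3-acyl shift, the known ring expansion of 2-alkenylcyclobutanones to cyclohex-3-enones, would move the carbonyl carbon onto the methyl-bearing olefin carbon and give the bicyclo[3.3.1]non-6-en-9-one lactone F3. Diimide (p-toluenesulfonyl hydrazide, NaOAc) would then reduce the cis-disubstituted ring olefin in the presence of the trisubstituted side-chain olefin and return the route at 16.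

2. Step 4. What may go wrong: poor discrimination between the two diastereotopic methylenes, giving a mixture of diastereomers at the ring CH that is carried through. Fallback, from 6 back to 8: the choice is made by a stoichiometric chiral base instead of a catalyst. Deprotonation of 6 with C2-symmetric lithium bis(1-phenylethyl)amide (the enantiomer giving the S configuration at the ring CH centre, chosen by the same criterion as the catalyst) in the presence of Me3SiCl (THF, −100 °C) should give the silyl enol ether F4. A Mukaiyama aldol addition of F4 to ethyl glyoxylate (BF3·OEt2, CH2Cl2, −78 °C) returns the route at 8.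

3. Step 6. What may go wrong: 1,2-addition of the Grignard reagent to the strained ketone, or proton transfer and retro-aldol equilibration of the magnesium enolate during hydroxymethylation. Fallback, from 10 back to 15: the enolate is trapped and isolated. Copper-catalysed addition of 12 to 10 in the presence of Me3SiCl should give the silyl enol ether F5. F5 is hydroxymethylated under Lewis-acid catalysis in aqueous medium (aq. CH2O, Yb(OSO2CF3)3, THF), again anti to the side chain, and acid then closes the lactone to 15.

**Further compounds**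
F1 | step 7 | 2-ethenyl derivative of 15, vinyl group cis to C-8 of the spirocycle | O=C1[C@@H](C=C)[C@@H]([C@H](C)CCC=C(C)C)[C@]12COC(=O)C2CCC(C)=C
F2 | step 7 | ring-closed bridged 2-alkenylcyclobutanone (eight-membered ring spanning the cyclobutanone, lactone retained) | O=C1[C@H]2C=C(C)CCC3C(=O)OC[C@@]13[C@@H]2[C@H](C)CCC=C(C)C
F3 | step 7 | 6,7-didehydro derivative of 16 (bicyclo[3.3.1]non-6-en-9-one lactone) | O=C1[C@@]2(C)CCC3C(=O)OC[C@@]13[C@H]([C@H](C)CCC=C(C)C)C=C2
F4 | step 4 | trimethyl{[(3S)-3-[(2R)-6-methylhept-5-en-2-yl]cyclobut-1-en-1-yl]oxy}silane | C[Si](C)(C)OC1=C[C@H]([C@H](C)CCC=C(C)C)C1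
F5 | step 6 | ethyl 5-methyl-2-{(4S)-4-[(2R)-6-methylhept-5-en-2-yl]-2-(trimethylsilyloxy)cyclobut-1-en-1-yl}hex-5-enoate | CCOC(=O)C(CCC(C)=C)C1=C(O[Si](C)(C)C)C[C@H]1[C@H](C)CCC=C(C)C
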